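## Retrosynthetic overview

1. Target 23 is a cis-(1R,3S)-1,2,3-trimethyltetrahydroisoquinoline joined at C7 to C1' of a 4,5-dimethoxy-7-methylnaphthalene. Both stereocenters are set last, by asymmetric hydrogenation of the N-methylisoquinolinium salt 22 (from 21 and MeOTf).
2. The C7–C1' biaryl bond comes from Suzuki coupling of 7-bromoisoquinoline 10 with naphthyl boronate 20. The naphthalene is built by Stobbe condensation and cyclisation from 11 and 12.
3. The strategy rests on the C1(CH3)–N2–C3(CH3) unit of the pyridine ring, with C4 unsubstituted. Taking out N2 and joining C1 to C3 leaves the C3=C2 bond of the 2,3-dimethylindene 8, whose CH2 is the later C4. Isoquinoline 10 therefore arises from 8 by oxidative insertion of one nitrogen atom.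
4. Indene 8 comes from aldehyde 1 and Meldrum's acid 2: reductive benzylation, C-methylation, Friedel–Crafts closure to indanone 6, then MeMgBr addition and dehydration.
5. Ring order: arene ring (bought), five-membered carbocycle (step 3), its expansion to the pyridine ring (step 5), second naphthalene ring (step 7), biaryl (step 12), reduction of the pyridinium ring to the piperidine ring (step 14).

Key step: step 5

Assumption: the C7–C1' biaryl axis has no descriptor in the target structure, so it is treated as not configurationally fixed and is not controlled. Stereocontrol concerns only C1 (R) and C3 (S), which are cis.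

Assumption: (R)-SegPhos is taken as the ligand hand that gives the 1R,3S series in step 14. This sense of induction is a prediction for this salt; the (S)-ligand is the mirror-image choice should it be reversed.

## Route

Step 1
Reactants: 1 4-bromo-3,5-dimethoxybenzaldehyde; 2 Meldrum's acid (2,2-dimethyl-1,3-dioxane-4,6-dione)
Product: 4 5-(4-bromo-3,5-dimethoxybenzyl)-2,2-dimethyl-1,3-dioxane-4,6-dione, via benzylidene Meldrum's acid 3 (not isolated)
Conditions: Hantzsch ester (1.1 equiv), L-proline (20 mol%), EtOH, rt
Reagents that add atoms: none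
Why: Knoevenagel condensation gives alkylidene 3, whose very electrophilic C=C bond accepts hydride from the Hantzsch ester (organocatalytic reductive alkylation of Meldrum's acid), a metal-free reduction that leaves the aryl bromide untouched.

Step 2
Reactants: 4 5-(4-bromo-3,5-dimethoxybenzyl)-2,2-dimethyl-1,3-dioxane-4,6-dione
Product: 5 5-(4-bromo-3,5-dimethoxybenzyl)-2,2,5-trimethyl-1,3-dioxane-4,6-dione
Conditions: MeI (1.5 equiv), K2CO3, DMF, rt
Reagents that add atoms: iodomethane, CI
Why: C-alkylation of the strongly acidic monosubstituted Meldrum's acid with MeI is fast and cannot over-alkylate, because the product carbon is quaternary.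

Step 3
Reactants: 5 5-(4-bromo-3,5-dimethoxybenzyl)-2,2,5-trimethyl-1,3-dioxane-4,6-dione
Product: 6 rac-6-bromo-5,7-dimethoxy-2-methyl-2,3-dihydro-1H-inden-1-one
Conditions: Sc(OTf)3 (10 mol%), MeNO2, 100 °C
Reagents that add atoms: none
Why: Lewis-acid-catalysed intramolecular Friedel–Crafts acylation by a Meldrum's acid carbonyl, with loss of acetone and CO2, closes the five-membered ketone ring at a position ortho to one methoxy group and para to the other (the two ortho positions are equivalent by symmetry); the C2 stereocenter is racemic and is erased in step 4.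

Step 4
Reactants: 6 rac-6-bromo-5,7-dimethoxy-2-methyl-2,3-dihydro-1H-inden-1-one
Product: 8 5-bromo-4,6-dimethoxy-2,3-dimethyl-1H-indene, via tertiary indanol 7 (not isolated)
Conditions: MeMgBr (3 equiv), THF, 0 °C to rt; aq. NH4Cl; then p-TsOH·H2O (5 mol%), toluene, 50 °C
Reagents that add atoms: methylmagnesium bromide, C[Mg]Br
Why: Grignard 1,2-addition gives tertiary benzylic alcohol 7, which should undergo E1 dehydration through a cation stabilised by the ortho and para methoxy groups to the thermodynamically preferred tetrasubstituted, arene-conjugated endocyclic alkene; MeMgBr does not exchange with the aryl bromide.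

Step 5
Reactants: 8 5-bromo-4,6-dimethoxy-2,3-dimethyl-1H-indene
Product: 10 7-bromo-6,8-dimethoxy-1,3-dimethylisoquinoline, via NH-aziridine 9 (not isolated)
Conditions: PhI(OAc)2 (2.5 equiv), ammonium carbamate (4 equiv), MeOH, 0 °C to rt
Reagents that add atoms: ammonium carbamate, NC(=O)[O-].[NH4+]
Why: PhI(OAc)2 and ammonia released from ammonium carbamate give an electrophilic iodonitrene that adds to the electron-rich tetrasubstituted C2=C3 bond of 8 to give aziridine 9; a second equivalent of the trivalent iodine oxidant puts a PhI leaving group on the aziridine nitrogen, and loss of iodobenzene with electrocyclic opening of the former C2–C3 bond gives a 4H-isoquinolinium ion that aromatises by loss of the C4 proton. The closest known reaction type is the oxidative nitrogen-atom insertion into substituted indenes with a trivalent iodine reagent and an ammonia surrogate, which gives isoquinolines. The pyridine ring is not closed end to end but arises by one-atom expansion of the cyclopentene ring (five to six members), with N–C1 and N–C3 formed in place of the C2–C3 bond, so the two methyl groups end up on C1 and C3 and the CH2 becomes C4–H. No stereocenter is created, since both aziridine carbons become sp2. The step needs chemoselectivity for the alkene over the dimethoxyarene and the C–Br bond: the styrene-type tetrasubstituted alkene is the most nucleophilic site, the arene is tempered by its bromine, and the oxidation-prone dimethoxynaphthalene is attached only afterwards.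

Step 6
Reactants: 11 2-bromo-5-methoxybenzaldehyde; 12 diethyl succinate
Product: 13 (E)-4-(2-bromo-5-methoxyphenyl)-3-(ethoxycarbonyl)but-3-enoic acid
Conditions: KOt-Bu (1.3 equiv), t-BuOH, reflux; then aq. HCl
Reagents that add atoms: none
Why: Stobbe condensation: the succinate enolate adds to the aldehyde, and lactonisation followed by base-induced ring opening gives the half-ester with the aryl group cis to the CH2CO2H arm (E), as required for the ring closure.

Step 7
Reactants: 13 (E)-4-(2-bromo-5-methoxyphenyl)-3-(ethoxycarbonyl)but-3-enoic acid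
Product: 14 ethyl 4-acetoxy-8-bromo-5-methoxy-2-naphthoate
Conditions: Ac2O, NaOAc, 140 °C
Reagents that add atoms: acetic anhydride, CC(=O)OC(C)=O
Why: Mixed-anhydride formation and intramolecular Friedel–Crafts acylation at the only free ortho position (ortho to OMe, the other being blocked by Br), then enolisation and O-acetylation, give the naphthyl acetate (Stobbe benzannulation).

Step 8
Reactants: 14 ethyl 4-acetoxy-8-bromo-5-methoxy-2-naphthoate
Product: 16 ethyl 8-bromo-4,5-dimethoxy-2-naphthoate, via naphthol 15 (not isolated)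
Conditions: K2CO3, EtOH, rt; evaporate; then MeI, K2CO3, DMF, 40 °C
Reagents that add atoms: iodomethane, CI
Why: Base-mediated ethanolysis of the aryl acetate (transesterification of the ethyl ester in EtOH is degenerate) followed by Williamson O-methylation of the naphthoxide.

Step 9
Reactants: 16 ethyl 8-bromo-4,5-dimethoxy-2-naphthoate
Product: 17 (8-bromo-4,5-dimethoxynaphthalen-2-yl)methanol
Conditions: LiAlH4, THF, 0 °C; aq. NaOH work-up
Reagents that add atoms: none
Why: Hydride reduction of the ester to the primary alcohol; at 0 °C LiAlH4 should not reduce the aryl bromide.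

Step 10
Reactants: 17 (8-bromo-4,5-dimethoxynaphthalen-2-yl)methanol
Product: 19 1-bromo-4,5-dimethoxy-7-methylnaphthalene, via benzylic bromide 18 (not isolated)
Conditions: CBr4, PPh3, CH2Cl2, 0 °C; silica plug; then LiBHEt3, THF, 0 °C
Reagents that add atoms: none
Why: Appel bromination gives the benzylic bromide, and SN2 displacement by hydride from LiBHEt3 gives the methyl group, the aryl C–Br bond being inert to this hydride at 0 °C.

Step 11
Reactants: 19 1-bromo-4,5-dimethoxy-7-methylnaphthalene
Product: 20 2-(4,5-dimethoxy-7-methylnaphthalen-1-yl)-4,4,5,5-tetramethyl-1,3,2-dioxaborolane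
Conditions: B2pin2, Pd(dppf)Cl2 (5 mol%), KOAc, 1,4-dioxane, 90 °C
Reagents that add atoms: bis(pinacolato)diboron, CC1(C)OB(B2OC(C)(C)C(C)(C)O2)OC1(C)C
Why: Miyaura borylation: oxidative addition of zerovalent palladium to the aryl bromide, acetate-assisted transmetalation with B2pin2 and reductive elimination.

Step 12
Reactants: 10 7-bromo-6,8-dimethoxy-1,3-dimethylisoquinoline; 20 2-(4,5-dimethoxy-7-methylnaphthalen-1-yl)-4,4,5,5-tetramethyl-1,3,2-dioxaborolane
Product: 21 7-(4,5-dimethoxy-7-methylnaphthalen-1-yl)-6,8-dimethoxy-1,3-dimethylisoquinoline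
Conditions: Pd(OAc)2 (5 mol%), SPhos (10 mol%), K3PO4, toluene/H2O, 100 °C
Reagents that add atoms: none
Why: Suzuki–Miyaura coupling; the bulky electron-rich biarylphosphine supports oxidative addition to the doubly ortho-substituted bromide and formation of the hindered biaryl, and the isoquinoline nitrogen is shielded from palladium by its two flanking methyl groups.

Step 13
Reactants: 21 7-(4,5-dimethoxy-7-methylnaphthalen-1-yl)-6,8-dimethoxy-1,3-dimethylisoquinoline
Product: 22 7-(4,5-dimethoxy-7-methylnaphthalen-1-yl)-6,8-dimethoxy-1,2,3-trimethylisoquinolin-2-ium trifluoromethanesulfonate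
Conditions: MeOTf (1.2 equiv), CH2Cl2, 0 °C to rt
Reagents that add atoms: methyl trifluoromethanesulfonate, COS(=O)(=O)C(F)(F)F
Why: Menshutkin-type N-alkylation of the pyridine nitrogen by the powerful methylating agent MeOTf, which overcomes the flanking 1- and 3-methyl groups; the aryl methyl ethers are not nucleophilic enough to compete.

Step 14
Reactants: 22 7-(4,5-dimethoxy-7-methylnaphthalen-1-yl)-6,8-dimethoxy-1,2,3-trimethylisoquinolin-2-ium trifluoromethanesulfonate
Product: 23 ancistrobrevine A, (1R,3S)-7-(4,5-dimethoxy-7-methylnaphthalen-1-yl)-6,8-dimethoxy-1,2,3-trimethyl-1,2,3,4-tetrahydroisoquinoline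
Conditions: H2 (50 bar), [Ir(cod)Cl]2 (2 mol%), (R)-SegPhos (4.4 mol%), Bu4NI (10 mol%), THF/CH2Cl2, 40 °C; then aq. Na2CO3
Reagents that add atoms: none
Why: Iridium-bisphosphine-catalysed asymmetric hydrogenation of an isoquinolinium salt: the chiral iridium hydride adds to C1 of the C1=N+ bond and sets C1 (R) under catalyst control, the resulting enamine is protonated at C4, and the second hydride adds to the C3=N+ iminium on the face anti to the pseudoaxial C1 methyl group, so both hydrogens enter on the same face and C3 (S) follows as the cis isomer; arenes and ethers are inert.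

## Compound list

1 | 4-bromo-3,5-dimethoxybenzaldehyde | COc1cc(C=O)cc(OC)c1Br | starting material
2 | Meldrum's acid (2,2-dimethyl-1,3-dioxane-4,6-dione) | CC1(C)OC(=O)CC(=O)O1 | starting material
3 | 5-(4-bromo-3,5-dimethoxybenzylidene)-2,2-dimethyl-1,3-dioxane-4,6-dione | COc1cc(C=C2C(=O)OC(C)(C)OC2=O)cc(OC)c1Br | intermediate
4 | 5-(4-bromo-3,5-dimethoxybenzyl)-2,2-dimethyl-1,3-dioxane-4,6-dione | COc1cc(CC2C(=O)OC(C)(C)OC2=O)cc(OC)c1Br | intermediate
5 | 5-(4-bromo-3,5-dimethoxybenzyl)-2,2,5-trimethyl-1,3-dioxane-4,6-dione | COc1cc(CC2(C)C(=O)OC(C)(C)OC2=O)cc(OC)c1Br | intermediate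
6 | rac-6-bromo-5,7-dimethoxy-2-methyl-2,3-dihydro-1H-inden-1-one | COc1cc2c(c(OC)c1Br)C(=O)C(C)C2 | intermediate
7 | 6-bromo-5,7-dimethoxy-1,2-dimethyl-2,3-dihydro-1H-inden-1-ol (racemic, mixture of diastereomers) | COc1cc2c(c(OC)c1Br)C(C)(O)C(C)C2 | intermediate
8 | 5-bromo-4,6-dimethoxy-2,3-dimethyl-1H-indene | CC1=C(C)c2c(OC)c(Br)c(OC)cc2C1 | intermediate
9 | NH-aziridine across the former C2=C3 bond of 8 (3-bromo-2,4-dimethoxy-1a,6a-dimethyl-1,1a,6,6a-tetrahydroindeno[1,2-b]azirine, racemic, cis-fused) | CC12Cc3cc(OC)c(Br)c(OC)c3C1(C)N2 | intermediate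
10 | 7-bromo-6,8-dimethoxy-1,3-dimethylisoquinoline | COc1cc2cc(C)nc(C)c2c(OC)c1Br | intermediate
11 | 2-bromo-5-methoxybenzaldehyde | COc1ccc(Br)c(C=O)c1 | starting material
12 | diethyl succinate | CCOC(=O)CCC(=O)OCC | starting material
13 | (E)-4-(2-bromo-5-methoxyphenyl)-3-(ethoxycarbonyl)but-3-enoic acid | CCOC(=O)/C(CC(=O)O)=C/c1cc(OC)ccc1Br | intermediate
14 | ethyl 4-acetoxy-8-bromo-5-methoxy-2-naphthoate | CCOC(=O)c1cc(OC(C)=O)c2c(OC)ccc(Br)c2c1 | intermediate
15 | ethyl 8-bromo-4-hydroxy-5-methoxy-2-naphthoate | CCOC(=O)c1cc(O)c2c(OC)ccc(Br)c2c1 | intermediate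
16 | ethyl 8-bromo-4,5-dimethoxy-2-naphthoate | CCOC(=O)c1cc(OC)c2c(OC)ccc(Br)c2c1 | intermediate
17 | (8-bromo-4,5-dimethoxynaphthalen-2-yl)methanol | OCc1cc(OC)c2c(OC)ccc(Br)c2c1 | intermediate
18 | 1-bromo-7-(bromomethyl)-4,5-dimethoxynaphthalene | BrCc1cc(OC)c2c(OC)ccc(Br)c2c1 | intermediate
19 | 1-bromo-4,5-dimethoxy-7-methylnaphthalene | Cc1cc(OC)c2c(OC)ccc(Br)c2c1 | intermediate
20 | 2-(4,5-dimethoxy-7-methylnaphthalen-1-yl)-4,4,5,5-tetramethyl-1,3,2-dioxaborolane | Cc1cc(OC)c2c(OC)ccc(B3OC(C)(C)C(C)(C)O3)c2c1 | intermediate
21 | 7-(4,5-dimethoxy-7-methylnaphthalen-1-yl)-6,8-dimethoxy-1,3-dimethylisoquinoline | COc1cc2cc(C)nc(C)c2c(OC)c1-c1ccc(OC)c2c(OC)cc(C)cc12 | intermediate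
22 | 7-(4,5-dimethoxy-7-methylnaphthalen-1-yl)-6,8-dimethoxy-1,2,3-trimethylisoquinolin-2-ium trifluoromethanesulfonate | COc1cc2cc(C)[n+](C)c(C)c2c(OC)c1-c1ccc(OC)c2c(OC)cc(C)cc12.[O-]S(=O)(=O)C(F)(F)F | intermediate
23 | ancistrobrevine A, (1R,3S)-7-(4,5-dimethoxy-7-methylnaphthalen-1-yl)-6,8-dimethoxy-1,2,3-trimethyl-1,2,3,4-tetrahydroisoquinoline | COc1cc2c(c(OC)c1-c1ccc(OC)c3c(OC)cc(C)cc13)[C@@H](C)N(C)[C@@H](C)C2 | target

## Step count and risks

Total step count: 14. Longest linear sequence: 9 steps (11 to 23 through steps 6 to 14); the isoquinoline branch needs 8 steps (1 to 23 through steps 1 to 5 and 12 to 14).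

The three steps most likely to fail:

1. Step 5 (key step). The nitrogen transfer may be outrun by oxidation of the electron-rich arene, or the ring-opened cation may be trapped by methanol instead of losing its proton. The fallback sets out from indene 8 and cleaves, then re-closes, the same C2=C3 bond around nitrogen by classical chemistry. Ozonolysis (O3, CH2Cl2/MeOH, −78 °C; then Me2S) should give the 1,5-diketone 1-(2-acetyl-4-bromo-3,5-dimethoxyphenyl)propan-2-one F1. Condensation of this diketone with NH4OAc in AcOH at 80 °C, through the 2-benzopyrylium ion, should close the pyridine ring and return to isoquinoline 10.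

2. Step 14. Facial discrimination by the catalyst may be poor on the N-methyl salt with its crowded C1 (peri to the 8-methoxy group), or reduction may stall at the dihydro stage. The fallback sets out from biaryl isoquinoline 21 and moves the N-methylation to the end. HCl in Et2O gives 7-(4,5-dimethoxy-7-methylnaphthalen-1-yl)-6,8-dimethoxy-1,3-dimethylisoquinolin-2-ium chloride F2. Hydrogenation of this N–H salt with the chloride-bridged dinuclear iridium hydride complex [{Ir(H)(difluorphos)}2(μ-Cl)3]Cl (H2 30 bar, dioxane/i-PrOH, 30 °C; basic work-up), a catalyst type established for isoquinolinium chlorides substituted at C1 and C3, should give the cis secondary amine (1R,3S)-7-(4,5-dimethoxy-7-methylnaphthalen-1-yl)-6,8-dimethoxy-1,3-dimethyl-1,2,3,4-tetrahydroisoquinoline F3, the ligand hand being whichever leads to the 1R,3S series. Reductive methylation with aqueous formaldehyde and NaBH(OAc)3 then returns to target 23.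

3. Step 12. Protodeboronation of the electron-rich naphthyl boronate may outpace transmetalation onto the doubly ortho-substituted arylpalladium species. The fallback sets out from bromonaphthalene 19 and replaces boron by zinc. Bromine–lithium exchange with n-BuLi (THF, −78 °C) gives (4,5-dimethoxy-7-methylnaphthalen-1-yl)lithium F4, and transmetalation with ZnCl2 gives (4,5-dimethoxy-7-methylnaphthalen-1-yl)zinc chloride F5. Negishi coupling of this zinc reagent with bromide 10 (Pd2(dba)3, XPhos, THF, 60 °C) should return to biaryl 21.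

Further compounds
F1 | step 5 | 1-(2-acetyl-4-bromo-3,5-dimethoxyphenyl)propan-2-one | CC(=O)Cc1cc(OC)c(Br)c(OC)c1C(C)=O
F2 | step 14 | 7-(4,5-dimethoxy-7-methylnaphthalen-1-yl)-6,8-dimethoxy-1,3-dimethylisoquinolin-2-ium chloride | COc1cc2cc(C)[nH+]c(C)c2c(OC)c1-c1ccc(OC)c2c(OC)cc(C)cc12.[Cl-]
F3 | step 14 | (1R,3S)-7-(4,5-dimethoxy-7-methylnaphthalen-1-yl)-6,8-dimethoxy-1,3-dimethyl-1,2,3,4-tetrahydroisoquinoline | COc1cc2c(c(OC)c1-c1ccc(OC)c3c(OC)cc(C)cc13)[C@@H](C)N[C@@H](C)C2
F4 | step 12 | (4,5-dimethoxy-7-methylnaphthalen-1-yl)lithium | [Li]c1ccc(OC)c2c(OC)cc(C)cc12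
F5 | step 12 | (4,5-dimethoxy-7-methylnaphthalen-1-yl)zinc chloride | Cl[Zn]c1ccc(OC)c2c(OC)cc(C)cc12
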